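**Plan**
1. Retrosynthesis: the side-chain ketone is taken back to a silyl ether, then the two cyclopentanone bonds C-3–C-4 and C-1–C-5 are cut together, which unfolds the bicycle to an open-chain α-bromo ketone carrying a pentan-3-one unit and an (E,E)-diene on the same quaternary carbon C-6.
2. Enabling feature: C-3/C-2(=O)/C-1 of the cyclopentanone is a 2-oxyallyl unit; C-4 and C-5 are the two carbons of an alkene held one atom (C-6) away from its terminus; the side-chain C=C makes the cation that develops at C-4 allylic as well as cyclopropylcarbinyl.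
3. Further cuts: the diene sp2–sp2 bond (Suzuki), C-5=C (Takai), C-1–C-6 (ketal Claisen of an allylic alcohol), the pyranone-bound alkene (aldol/elimination); the side chain comes from a propargylation.
4. Forward order: pyranone, allylic alcohol, quaternary carbon, vinyl iodide, diene, bromo ketone; in the key step the cyclopropane closes first and the cyclopentanone second; desilylation and oxidation finish.
5. Stereochemistry: C-6 from methyl (R)-lactate by 1,3-chirality transfer in a chair Claisen; the side-chain methyl center from (S)-but-3-yn-2-ol; C-1, C-5 and C-4 in the key step from C-6 and the E-alkene; C-3 by equilibration; alkene geometries from E1cB elimination, Takai olefination and syn-hydroboration.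

Key step: step 18

Locants: ring atoms follow bicyclo[3.1.0]hexan-2-one numbering (C-1 quaternary CMe next to the carbonyl C-2; C-3 CHMe; C-4 CH bearing the heptenyl chain; C-5 cyclopropane CH; C-6 cyclopropane carbon with methyl and pyranone). The same numbers name these carbons in open-chain precursors.
Assumption: the C-3 methyl of the target, trans to the C-4 alkenyl group, is taken to be the thermodynamically preferred epimer of this cyclopentanone, so base equilibration should converge on it.

**Route**

Step 1
Reactants: 1 methyl 2-methyl-3-oxopentanoate; 2 N-methoxy-N-methylpropanamide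
Product: 3 methyl 2,4-dimethyl-3,5-dioxoheptanoate (stereoisomer and tautomer mixture)
Conditions: NaH, THF, 0 °C; n-BuLi, −10 °C; then 2, −10 °C → rt; aq. HCl work-up
Reagents that add atoms: none
Why: Double deprotonation makes the γ-carbon of the β-keto ester the most nucleophilic site and the Weinreb amide stops at the ketone stage, so C-acylation should give the 3,5-diketo ester (dianion acylation of a β-keto ester).

Step 2
Reactants: 3 methyl 2,4-dimethyl-3,5-dioxoheptanoate
Product: 4 6-ethyl-4-hydroxy-3,5-dimethyl-2H-pyran-2-one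
Conditions: DBU, toluene, reflux; aq. HCl work-up
Reagents that add atoms: none
Why: The enol oxygen of the terminal ketone attacks the methyl ester and methanol is lost to give the 4-hydroxy-2-pyranone (base-mediated lactonisation of a 3,5-diketo ester).

Step 3
Reactants: 4 6-ethyl-4-hydroxy-3,5-dimethyl-2H-pyran-2-one
Product: 5 6-ethyl-2-methoxy-3,5-dimethyl-4H-pyran-4-one
Conditions: MeOTf, CH2Cl2, rt; aq. NaHCO3 work-up
Reagents that add atoms: methyl trifluoromethanesulfonate, COS(=O)(=O)C(F)(F)F
Why: The hard methylating agent alkylates the lactone carbonyl oxygen, the most basic site, and loss of the hydroxyl proton should leave the 2-methoxy-4-pyranone (regioselective O-methylation of a 4-hydroxy-2-pyranone).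

Step 4
Reactants: 6 methyl (R)-lactate
Product: 7 methyl (2R)-2-(tert-butyldimethylsilyloxy)propanoate
Conditions: TBSCl, imidazole, DMF, rt
Reagents that add atoms: tert-butyldimethylsilyl chloride, CC(C)(C)[Si](C)(C)Cl
Why: Silylation of the secondary alcohol leaves the lactate stereocenter untouched (silyl ether protection).

Step 5
Reactants: 7 methyl (2R)-2-(tert-butyldimethylsilyloxy)propanoate
Product: 8 (2R)-2-(tert-butyldimethylsilyloxy)propanal
Conditions: i-Bu2AlH, CH2Cl2, −78 °C; aq. Rochelle salt work-up
Reagents that add atoms: none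
Why: At −78 °C the hydride reduction of the ester stops at the aldehyde oxidation level and the α-silyloxy stereocenter should not epimerise (half-reduction with i-Bu2AlH).

Step 6
Reactants: 5 6-ethyl-2-methoxy-3,5-dimethyl-4H-pyran-4-one; 8 (2R)-2-(tert-butyldimethylsilyloxy)propanal
Product: 9 6-[(4R)-4-(tert-butyldimethylsilyloxy)-3-hydroxypentan-2-yl]-2-methoxy-3,5-dimethyl-4H-pyran-4-one (mixture of diastereomers at the two new centers)
Conditions: LiN(SiMe3)2, THF, −78 °C; then 8, −78 °C; aq. NH4Cl
Reagents that add atoms: none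
Why: The CH2 of the 6-ethyl group is the vinylogous α-position of the pyranone carbonyl and after deprotonation it adds to the aldehyde (vinylogous aldol addition), the two new centers being removed in step 7 so that all diastereomers converge.

Step 7
Reactants: 9 aldol adduct
Product: 11 6-[(2E,4R)-4-(tert-butyldimethylsilyloxy)pent-2-en-2-yl]-2-methoxy-3,5-dimethyl-4H-pyran-4-one, via mesylate 10 (not isolated)
Conditions: MsCl, Et3N, CH2Cl2, 0 °C; then DBU, rt
Reagents that add atoms: none
Why: Mesylate 10 loses methanesulfonate by E1cB elimination through the pyranone-stabilised carbanion, and the conjugated trisubstituted alkene should form with the pyranone trans to the chain (E) while the silyloxy stereocenter is untouched (mesylation/elimination).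

Step 8
Reactants: 11 silyl ether
Product: 12 6-[(2E,4R)-4-hydroxypent-2-en-2-yl]-2-methoxy-3,5-dimethyl-4H-pyran-4-one
Conditions: HF·pyridine, pyridine, THF, 0 °C → rt
Reagents that add atoms: none
Why: Buffered fluoride cleaves the allylic silyl ether without ionising the allylic C–O bond (desilylation).

Step 9
Reactants: 12 allylic alcohol; 13 3,3-dimethoxypentane
Product: 15 (5S,6E)-5-(6-methoxy-3,5-dimethyl-4-oxo-4H-pyran-2-yl)-4,5-dimethyloct-6-en-3-one (both epimers at the carbon next to the ketone), via allyl enol ether 14 (not isolated)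
Conditions: 13 (excess), EtCO2H (cat.), xylene, 140 °C, MeOH distilled off
Reagents that add atoms: none
Why: Acid-catalysed ketal exchange and loss of methanol give allyl enol ether 14, whose [3,3] shift through a chair with the carbinol methyl equatorial should transfer the (R) carbinol configuration across the E-alkene to the new quaternary carbon C-6 (S) while forming the C-1–C-6 bond and an E-propenyl group (ketal Claisen rearrangement with 1,3-chirality transfer), the C-1 center forming as a mixture that is erased in step 18.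

Step 10
Reactants: 15 Claisen ketone
Product: 17 (2S)-2-(6-methoxy-3,5-dimethyl-4-oxo-4H-pyran-2-yl)-2,3-dimethyl-4-oxohexanal (both epimers at the carbon next to the ketone), via diol 16 (not isolated)
Conditions: OsO4 (cat.), NaIO4, 2,6-lutidine, dioxane/H2O, rt
Reagents that add atoms: sodium periodate, [Na+].[O-]I(=O)(=O)=O; osmium tetroxide (catalytic oxygen carrier), O=[Os](=O)(=O)=O
Why: Catalytic OsO4 dihydroxylates the only unhindered, electron-rich alkene to diol 16 and NaIO4 cleaves it to the aldehyde, the tetrasubstituted vinylogous-ester double bonds of the pyranone being unreactive (Lemieux–Johnson oxidation).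

Step 11
Reactants: 17 keto aldehyde
Product: 18 (5R,6E)-7-iodo-5-(6-methoxy-3,5-dimethyl-4-oxo-4H-pyran-2-yl)-4,5-dimethylhept-6-en-3-one (both epimers at the carbon next to the ketone)
Conditions: CrCl2, CHI3, THF, 0 °C → rt
Reagents that add atoms: iodoform, IC(I)I
Why: The gem-dichromium species made from CHI3 and CrCl2 adds to the aldehyde but not to the ketone, and anti elimination should give the E-vinyl iodide (Takai olefination).

Step 12
Reactants: 19 (S)-but-3-yn-2-ol
Product: 20 (S)-but-3-yn-2-yl methanesulfonate
Conditions: MsCl, Et3N, CH2Cl2, −78 → 0 °C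
Reagents that add atoms: methanesulfonyl chloride, CS(=O)(=O)Cl
Why: O-Sulfonylation turns the propargylic alcohol into a leaving group with retention at the stereocenter (mesylation).

Step 13
Reactants: 20 (S)-but-3-yn-2-yl methanesulfonate; 21 propanal
Product: 23 (3S,4R)-4-methylhex-5-yn-3-ol, via allenylzinc 22 (not isolated)
Conditions: Pd(OAc)2 (cat.), PPh3 (cat.), Et2Zn, THF, −78 → −20 °C
Reagents that add atoms: none
Why: Zerovalent palladium displaces the mesylate in an anti SN2′ sense, transmetalation gives the configurationally defined allenylzinc 22, and its addition to propanal through a cyclic SE2′ transition state should set the methyl-bearing center as R and the anti carbinol as S (Marshall propargylation), the carbinol configuration being erased in step 20.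

Step 14
Reactants: 23 (3S,4R)-4-methylhex-5-yn-3-ol
Product: 24 tert-butyldimethyl{[(3S,4R)-4-methylhex-5-yn-3-yl]oxy}silane
Conditions: TBSCl, imidazole, DMF, rt
Reagents that add atoms: tert-butyldimethylsilyl chloride, CC(C)(C)[Si](C)(C)Cl
Why: Silylation masks the carbinol for the base, boron and cation chemistry that follows (silyl ether protection).

Step 15
Reactants: 24 silyl ether
Product: 25 tert-butyldimethyl{[(3S,4R)-4-methylhept-5-yn-3-yl]oxy}silane
Conditions: n-BuLi, THF, −78 °C; MeI, −78 °C → rt
Reagents that add atoms: iodomethane, CI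
Why: The terminal alkyne is deprotonated and methylated by SN2 without touching the two stereocenters (alkyne alkylation).

Step 16
Reactants: 25 internal alkyne; 18 vinyl iodide
Product: 27 (5S,6E,8E,10R,11S)-11-(tert-butyldimethylsilyloxy)-5-(6-methoxy-3,5-dimethyl-4-oxo-4H-pyran-2-yl)-4,5,8,10-tetramethyltrideca-6,8-dien-3-one (both epimers at the carbon next to the ketone), via alkenylborane 26 (not isolated)
Conditions: Cy2BH, THF, 0 °C → rt; then 18, Pd(PPh3)4 (cat.), aq. K3PO4, THF, 50 °C
Reagents that add atoms: none
Why: Syn-hydroboration puts boron on the less hindered, methyl-bearing alkyne carbon to give (E)-alkenylborane 26, which should couple with the vinyl iodide with retention at both partners to give the (E,E)-diene while ketone, silyl ether and pyranone stay inert (hydroboration/Suzuki–Miyaura coupling).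

Step 17
Reactants: 27 diene ketone
Product: 29 (5S,6E,8E,10R,11S)-2-bromo-11-(tert-butyldimethylsilyloxy)-5-(6-methoxy-3,5-dimethyl-4-oxo-4H-pyran-2-yl)-4,5,8,10-tetramethyltrideca-6,8-dien-3-one (mixture of diastereomers at the two carbons next to the ketone), via silyl enol ether 28 (not isolated)
Conditions: LiN(SiMe3)2, TMSCl, THF, −78 °C; then NBS, −78 → 0 °C
Reagents that add atoms: N-bromosuccinimide, O=C1CCC(=O)N1Br
Why: The kinetic base removes a proton from the unhindered ethyl CH2 (C-3) and not from the neopentyl-type methine C-1, and silyl enol ether 28 should be brominated by NBS much faster than the diene (regioselective α-bromination via a silyl enol ether), the diastereomers converging in step 18.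

Step 18
Reactants: 29 α-bromo ketone
Product: 32 (1S,3S,4R,5S,6S)-4-[(2E,4R,5S)-5-(tert-butyldimethylsilyloxy)-4-methylhept-2-en-2-yl]-6-(6-methoxy-3,5-dimethyl-4-oxo-4H-pyran-2-yl)-1,3,6-trimethylbicyclo[3.1.0]hexan-2-one, via oxyallyl cation 30 (not isolated), via C-3 epimer 31 (not isolated)
Conditions: Et3N, HFIP (high dilution), 0 °C → rt; concentrate; then DBU (cat.), CH2Cl2, rt
Reagents that add atoms: none
Why: Proposed new method: base-assisted loss of HBr from 29 in the ionising, weakly nucleophilic solvent gives the 2-oxyallyl cation 30 (C-1/C-2/C-3), whose C-1 terminus is captured by the near carbon of the diene on the same quaternary carbon C-6, closing the cyclopropane by a 3-exo-trig homoallyl-to-cyclopropylcarbinyl cyclisation (C-1–C-5 bond) and leaving an allylic, cyclopropylcarbinyl cation at C-4, which the enol carbon C-3 then captures in a 5-(enolendo)-exo-trig closure of the cyclopentanone (C-3–C-4 bond), a formal intramolecular (3+2) cycloaddition. The closest known reaction type is the (3+2) cyclopentanone annulation of oxyallyl cations, generated from α-halo ketones with base in fluorinated alcohols or reductively from α,α′-dibromo ketones, with cation-stabilising alkenes such as styrenes, dienes, enol ethers and indoles, combined here with the familiar homoallyl/cyclopropylcarbinyl cation cyclisation; a one-atom tether between oxyallyl and alkene has not been shown. C-6 is the only stereocenter of 29 that matters, because C-1 and C-3 are planarised and all diastereomers converge: the new ring must form cis to one C-6 substituent, and the small methyl should take this endo position and leave the ortho-substituted pyranone exo, which sets C-1 and C-5, while C-4 follows from the E geometry of the disubstituted alkene in a suprafacial closure that keeps the alkenyl group anti to C-6. C-3 is set last: the W-shaped oxyallyl should give the cis-1,3-dimethyl adduct 31, which DBU should equilibrate to 32 with the methyl trans to the neighbouring alkenyl group. The step needs C-alkylation at C-4 in preference to closure at the far allyl terminus (seven-membered ring), closure through oxygen, solvent capture or proton loss to an enone; the s-trans diene, the concentration of charge at the cyclopropylcarbinyl carbon, high dilution and the low nucleophilicity of HFIP should secure this.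

Step 19
Reactants: 32 bicyclic silyl ether
Product: 33 (1S,3S,4R,5S,6S)-4-[(2E,4R,5S)-5-hydroxy-4-methylhept-2-en-2-yl]-6-(6-methoxy-3,5-dimethyl-4-oxo-4H-pyran-2-yl)-1,3,6-trimethylbicyclo[3.1.0]hexan-2-one
Conditions: HF·pyridine, pyridine, THF, 0 °C → rt
Reagents that add atoms: none
Why: HF·pyridine cleaves the hindered secondary silyl ether and should leave cyclopropyl ketone, alkene and pyranone untouched (desilylation).

Step 20
Reactants: 33 bicyclic alcohol
Product: 34 (1S,3S,4R,5S,6S)-6-(6-methoxy-3,5-dimethyl-4-oxo-4H-pyran-2-yl)-1,3,6-trimethyl-4-[(2E,4R)-4-methyl-5-oxohept-2-en-2-yl]bicyclo[3.1.0]hexan-2-one (CNP0216193.1)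
Conditions: Dess–Martin periodinane, NaHCO3, CH2Cl2, 0 °C → rt
Reagents that add atoms: none
Why: Buffered Dess–Martin oxidation converts the carbinol into the ethyl ketone under neutral conditions that should neither epimerise the adjacent methyl-bearing center nor move the β,γ-alkene into conjugation (Dess–Martin oxidation).

**Compound list**
1 | methyl 2-methyl-3-oxopentanoate | CCC(=O)C(C)C(=O)OC | starting material
2 | N-methoxy-N-methylpropanamide | CCC(=O)N(C)OC | starting material
3 | methyl 2,4-dimethyl-3,5-dioxoheptanoate (stereoisomer mixture) | CCC(=O)C(C)C(=O)C(C)C(=O)OC | intermediate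
4 | 6-ethyl-4-hydroxy-3,5-dimethyl-2H-pyran-2-one | CCc1oc(=O)c(C)c(O)c1C | intermediate
5 | 6-ethyl-2-methoxy-3,5-dimethyl-4H-pyran-4-one | CCc1oc(OC)c(C)c(=O)c1C | intermediate
6 | methyl (R)-lactate | C[C@@H](O)C(=O)OC | starting material
7 | methyl (2R)-2-(tert-butyldimethylsilyloxy)propanoate | C[C@@H](O[Si](C)(C)C(C)(C)C)C(=O)OC | intermediate
8 | (2R)-2-(tert-butyldimethylsilyloxy)propanal | C[C@@H](O[Si](C)(C)C(C)(C)C)C=O | intermediate
9 | 6-[(4R)-4-(tert-butyldimethylsilyloxy)-3-hydroxypentan-2-yl]-2-methoxy-3,5-dimethyl-4H-pyran-4-one (diastereomer mixture) | C[C@@H](O[Si](C)(C)C(C)(C)C)C(O)C(C)c1oc(OC)c(C)c(=O)c1C | intermediate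
10 | methanesulfonate of 9 (diastereomer mixture) | C[C@@H](O[Si](C)(C)C(C)(C)C)C(OS(C)(=O)=O)C(C)c1oc(OC)c(C)c(=O)c1C | intermediate (not isolated)
11 | 6-[(2E,4R)-4-(tert-butyldimethylsilyloxy)pent-2-en-2-yl]-2-methoxy-3,5-dimethyl-4H-pyran-4-one | C[C@@H](O[Si](C)(C)C(C)(C)C)/C=C(\C)c1oc(OC)c(C)c(=O)c1C | intermediate
12 | 6-[(2E,4R)-4-hydroxypent-2-en-2-yl]-2-methoxy-3,5-dimethyl-4H-pyran-4-one | C[C@@H](O)/C=C(\C)c1oc(OC)c(C)c(=O)c1C | intermediate
13 | 3,3-dimethoxypentane | CCC(OC)(OC)CC | starting material
14 | 6-[(2E,4R)-4-(pent-2-en-3-yloxy)pent-2-en-2-yl]-2-methoxy-3,5-dimethyl-4H-pyran-4-one (enol ether E/Z mixture) | CC=C(CC)O[C@H](C)/C=C(\C)c1oc(OC)c(C)c(=O)c1C | intermediate (not isolated)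
15 | (5S,6E)-5-(6-methoxy-3,5-dimethyl-4-oxo-4H-pyran-2-yl)-4,5-dimethyloct-6-en-3-one (C-4 epimers) | CCC(=O)C(C)[C@](C)(/C=C/C)c1oc(OC)c(C)c(=O)c1C | intermediate
16 | 6,7-dihydroxy-5-(6-methoxy-3,5-dimethyl-4-oxo-4H-pyran-2-yl)-4,5-dimethyloctan-3-one, quaternary center as in 15 (diastereomer mixture) | CCC(=O)C(C)[C@](C)(C(O)C(C)O)c1oc(OC)c(C)c(=O)c1C | intermediate (not isolated)
17 | (2S)-2-(6-methoxy-3,5-dimethyl-4-oxo-4H-pyran-2-yl)-2,3-dimethyl-4-oxohexanal (C-3 epimers) | CCC(=O)C(C)[C@](C)(C=O)c1oc(OC)c(C)c(=O)c1C | intermediate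
18 | (5R,6E)-7-iodo-5-(6-methoxy-3,5-dimethyl-4-oxo-4H-pyran-2-yl)-4,5-dimethylhept-6-en-3-one (C-4 epimers) | CCC(=O)C(C)[C@](C)(/C=C/I)c1oc(OC)c(C)c(=O)c1C | intermediate
19 | (S)-but-3-yn-2-ol | C[C@H](O)C#C | starting material
20 | (S)-but-3-yn-2-yl methanesulfonate | C[C@H](OS(C)(=O)=O)C#C | intermediate
21 | propanal | CCC=O | starting material
22 | (aR)-buta-1,2-dien-1-yl(ethyl)zinc (axial chirality not encoded in the SMILES) | CC[Zn]C=C=CC | intermediate (not isolated)
23 | (3S,4R)-4-methylhex-5-yn-3-ol | CC[C@H](O)[C@H](C)C#C | intermediate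
24 | tert-butyldimethyl{[(3S,4R)-4-methylhex-5-yn-3-yl]oxy}silane | CC[C@H](O[Si](C)(C)C(C)(C)C)[C@H](C)C#C | intermediate
25 | tert-butyldimethyl{[(3S,4R)-4-methylhept-5-yn-3-yl]oxy}silane | CC[C@H](O[Si](C)(C)C(C)(C)C)[C@H](C)C#CC | intermediate
26 | dicyclohexyl[(2Z,4R,5S)-5-(tert-butyldimethylsilyloxy)-4-methylhept-2-en-2-yl]borane | CC[C@H](O[Si](C)(C)C(C)(C)C)[C@H](C)/C=C(\C)B(C1CCCCC1)C1CCCCC1 | intermediate (not isolated)
27 | (5S,6E,8E,10R,11S)-11-(tert-butyldimethylsilyloxy)-5-(6-methoxy-3,5-dimethyl-4-oxo-4H-pyran-2-yl)-4,5,8,10-tetramethyltrideca-6,8-dien-3-one (C-4 epimers) | CCC(=O)C(C)[C@](C)(/C=C/C(C)=C/[C@@H](C)[C@H](CC)O[Si](C)(C)C(C)(C)C)c1oc(OC)c(C)c(=O)c1C | intermediate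
28 | trimethylsilyl enol ether of 27 toward the ethyl CH2 (isomer mixture) | CC=C(O[Si](C)(C)C)C(C)[C@](C)(/C=C/C(C)=C/[C@@H](C)[C@H](CC)O[Si](C)(C)C(C)(C)C)c1oc(OC)c(C)c(=O)c1C | intermediate (not isolated)
29 | (5S,6E,8E,10R,11S)-2-bromo-11-(tert-butyldimethylsilyloxy)-5-(6-methoxy-3,5-dimethyl-4-oxo-4H-pyran-2-yl)-4,5,8,10-tetramethyltrideca-6,8-dien-3-one (C-2 and C-4 epimers) | CC(Br)C(=O)C(C)[C@](C)(/C=C/C(C)=C/[C@@H](C)[C@H](CC)O[Si](C)(C)C(C)(C)C)c1oc(OC)c(C)c(=O)c1C | intermediate
30 | 2-oxyallyl cation (zwitterion) from 29 by loss of HBr, quaternary center as in 29 | C[CH+]C([O-])=C(C)[C@](C)(/C=C/C(C)=C/[C@@H](C)[C@H](CC)O[Si](C)(C)C(C)(C)C)c1oc(OC)c(C)c(=O)c1C | intermediate (not isolated)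
31 | (1S,3R,4R,5S,6S) C-3 epimer of 32 (3-methyl cis to the 1-methyl and to the 4-alkenyl group) | CC[C@H](O[Si](C)(C)C(C)(C)C)[C@H](C)/C=C(\C)[C@H]1[C@@H](C)C(=O)[C@@]2(C)[C@@H]1[C@]2(C)c1oc(OC)c(C)c(=O)c1C | intermediate (not isolated)
32 | (1S,3S,4R,5S,6S)-4-[(2E,4R,5S)-5-(tert-butyldimethylsilyloxy)-4-methylhept-2-en-2-yl]-6-(6-methoxy-3,5-dimethyl-4-oxo-4H-pyran-2-yl)-1,3,6-trimethylbicyclo[3.1.0]hexan-2-one (6-methyl endo; 4-alkenyl anti to C-6; 3-methyl trans to the 4-alkenyl) | CC[C@H](O[Si](C)(C)C(C)(C)C)[C@H](C)/C=C(\C)[C@H]1[C@H](C)C(=O)[C@@]2(C)[C@@H]1[C@]2(C)c1oc(OC)c(C)c(=O)c1C | intermediate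
33 | (1S,3S,4R,5S,6S)-4-[(2E,4R,5S)-5-hydroxy-4-methylhept-2-en-2-yl]-6-(6-methoxy-3,5-dimethyl-4-oxo-4H-pyran-2-yl)-1,3,6-trimethylbicyclo[3.1.0]hexan-2-one | CC[C@H](O)[C@H](C)/C=C(\C)[C@H]1[C@H](C)C(=O)[C@@]2(C)[C@@H]1[C@]2(C)c1oc(OC)c(C)c(=O)c1C | intermediate
34 | (1S,3S,4R,5S,6S)-6-(6-methoxy-3,5-dimethyl-4-oxo-4H-pyran-2-yl)-1,3,6-trimethyl-4-[(2E,4R)-4-methyl-5-oxohept-2-en-2-yl]bicyclo[3.1.0]hexan-2-one | CCC(=O)[C@H](C)/C=C(\C)[C@H]1[C@H](C)C(=O)[C@@]2(C)[C@@H]1[C@]2(C)c1oc(OC)c(C)c(=O)c1C | target

**Count and risks**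
Total steps: 20. Longest linear sequence: 14 steps (steps 1–3, 6–11, 16–20); steps 4–5 and 12–15 are side branches.

Steps most likely to fail:

Step 18 (proposed new method). What may go wrong: the oxyallyl cation is diverted (proton loss to an enone, solvent capture, closure through oxygen or at the far allyl terminus), or the facial selectivity at C-6 is poor. The fallback uses known reactions, sets out from aldehyde 17 and alkyne 25, and returns at 32. Aldehyde 17 would be converted with dimethylsulfonium methylide (Me3SI, KN(SiMe3)2, THF, 0 °C; Corey–Chaykovsky) into the terminal epoxide F1. KOt-Bu in t-BuOH would then let the tertiary ketone enolate open the epoxide in a 3-exo-tet mode with inversion at C-5, closing the cyclopropane (C-1–C-5 bond) to the cyclopropylmethanol F2; the isomer with acyl and hydroxymethyl cis to each other and to the C-6 methyl would be separated. Dess–Martin oxidation would give the keto aldehyde F3, and KOH in MeOH would close the cyclopentenone F4 by aldol condensation (C-3–C-4 bond). Alkyne 25 would be hydrozirconated with excess Cp2Zr(H)Cl (THF, 50 °C) to the alkenylzirconocene F5, which with catalytic Ni(acac)2 should add in conjugate fashion to F4 from the face anti to the cyclopropane. Protonation and DBU equilibration at C-3 would then give 32.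

Step 9. What may go wrong: the allylic alcohol ionises under the hot, acidic conditions (loss of configurational purity, elimination), or the rearrangement is sluggish at the fully substituted alkene terminus. The fallback sets out from 12 and returns at 15. Alcohol 12 would be acylated with propanoyl chloride (pyridine, DMAP) to the propanoate F6. Ireland–Claisen rearrangement (LiN(i-Pr)2, TMSCl, THF, −78 °C → rt) through the silyl ketene acetal F7 would give, after hydrolysis, the acid F8 by the same chair-controlled chirality transfer, but under base and at low temperature. (COCl)2 with catalytic DMF would give the acid chloride F9, and EtMgBr with catalytic Fe(acac)3 at −78 °C would give ethyl ketone 15.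

Step 16. What may go wrong: regiocontrol in the hydroboration is incomplete, or the hindered alkenylborane transmetalates slowly and is lost by protodeboronation. The fallback sets out from 25 and 18 and returns at 27. Alkyne 25 would be hydrostannated (Bu3SnH, Pd(PPh3)2Cl2 cat., THF) to the (E)-alkenylstannane F10, which can be purified from its regioisomer. F10 would then be coupled with 18 under base-free Stille conditions (Pd2(dba)3, AsPh3, CuI, DMF) to give 27.

**Further compounds**
F1 | step 18 | 4-methyl-5-(6-methoxy-3,5-dimethyl-4-oxo-4H-pyran-2-yl)-5-(oxiran-2-yl)hexan-3-one, quaternary center as in 17 (diastereomer mixture) | CCC(=O)C(C)[C@](C)(C1CO1)c1oc(OC)c(C)c(=O)c1C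
F2 | step 18 | 1-[(1S,2S,3S)-3-(hydroxymethyl)-2-(6-methoxy-3,5-dimethyl-4-oxo-4H-pyran-2-yl)-1,2-dimethylcyclopropyl]propan-1-one (acyl and hydroxymethyl cis to each other and to the ring methyl at the pyranone carbon) | CCC(=O)[C@@]1(C)[C@@H](CO)[C@]1(C)c1oc(OC)c(C)c(=O)c1C
F3 | step 18 | cyclopropanecarbaldehyde from oxidation of F2 (same configuration) | CCC(=O)[C@@]1(C)[C@@H](C=O)[C@]1(C)c1oc(OC)c(C)c(=O)c1C
F4 | step 18 | (1S,5S,6S)-6-(6-methoxy-3,5-dimethyl-4-oxo-4H-pyran-2-yl)-1,3,6-trimethylbicyclo[3.1.0]hex-3-en-2-one (6-methyl endo) | C1=C(C)C(=O)[C@@]2(C)[C@@H]1[C@]2(C)c1oc(OC)c(C)c(=O)c1C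
F5 | step 18 | chlorobis(cyclopentadienyl)[(2E,4R,5S)-5-(tert-butyldimethylsilyloxy)-4-methylhept-2-en-2-yl]zirconium | CC[C@H](O[Si](C)(C)C(C)(C)C)[C@H](C)/C=C(\C)[Zr](Cl)(C1C=CC=C1)C1C=CC=C1
F6 | step 9 | (2R,3E)-4-(6-methoxy-3,5-dimethyl-4-oxo-4H-pyran-2-yl)pent-3-en-2-yl propanoate | CCC(=O)O[C@H](C)/C=C(\C)c1oc(OC)c(C)c(=O)c1C
F7 | step 9 | trimethylsilyl ketene acetal of F6 (geometry mixture) | CC=C(O[Si](C)(C)C)O[C@H](C)/C=C(\C)c1oc(OC)c(C)c(=O)c1C
F8 | step 9 | (4E)-3-(6-methoxy-3,5-dimethyl-4-oxo-4H-pyran-2-yl)-2,3-dimethylhex-4-enoic acid, quaternary center as in 15 (C-2 epimers) | OC(=O)C(C)[C@](C)(/C=C/C)c1oc(OC)c(C)c(=O)c1C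
F9 | step 9 | acid chloride of F8 | ClC(=O)C(C)[C@](C)(/C=C/C)c1oc(OC)c(C)c(=O)c1C
F10 | step 16 | tributyl[(2E,4R,5S)-5-(tert-butyldimethylsilyloxy)-4-methylhept-2-en-2-yl]stannane | CC[C@H](O[Si](C)(C)C(C)(C)C)[C@H](C)/C=C(\C)[Sn](CCCC)(CCCC)CCCC
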